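Ring A is taken apart completely. Its C1-OMe/C3-OH/C5-OH array, with the CH2 bridge on C4 between the two hydroxyl carbons and hydrogens on C2 and C6, is exactly what a 3-alkoxycyclobutenone and an alkoxyacetylene assemble in a Danheiser benzannulation. In one heating operation the cyclobutenone opens to a vinylketene, adds methoxyacetylene (bonds C2–C3 and C1–C6) and recloses C3–C4 by 6π electrocyclisation, giving the ring-A phenol with C5 masked as a tert-butyl ether. The precursor is a racemic 3-tert-butoxycyclobutenone whose C4 carries the fully substituted, benzyl-protected ring B through a CH2 group. Afterwards ring A needs only tert-butyl removal, one acetylation and hydrogenolysis.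

Key step: step 8

Remarks and assumptions:
- Ring A is numbered C1 (OMe), C2 (H), C3 (OH), C4 (CH2 bridge), C5 (OH), C6 (acetyl); ring B is the C-methylated ring.
- Ar stands throughout for the ring-B group 3-acetyl-4,6-bis(benzyloxy)-2-methoxy-5-methylphenyl.
- The target is achiral; the stereocentres of 18, 24 and 26 are racemic and disappear on aromatisation.
- Compounds 1, 5, 10 and 19 are taken to be purchasable; the two alkoxyacetylenes are not stock items and are made in steps 5 and 7.

Step 1
Reactants: 1 2',4'-dihydroxy-6'-methoxyacetophenone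
Product: 2 1-(2,4-dihydroxy-6-methoxy-3-methylphenyl)ethanone
Conditions: MeI (1.05 equiv), KOH, MeOH, 0 °C → 50 °C
Reagents that add atoms: iodomethane, CI
Why: Base-mediated nuclear C-methylation of the phloroacetophenone dianion should go to C3', the carbon flanked by both phenoxide oxygens, with methanol solvation disfavouring O-alkylation and near-stoichiometric MeI limiting a second methylation at C5'.

Step 2
Reactants: 2 1-(2,4-dihydroxy-6-methoxy-3-methylphenyl)ethanone
Product: 3 3-acetyl-4,6-dihydroxy-2-methoxy-5-methylbenzaldehyde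
Conditions: POCl3–DMF (1.2 equiv, preformed), MeCN, 0 °C → rt; then H2O, 50 °C
Reagents that add atoms: N,N-dimethylformamide, CN(C)C=O; water, O
Why: Vilsmeier–Haack formylation can only strike the one unsubstituted ring carbon (ortho to OH and OMe, para to OH), and a stoichiometric reagent at low temperature keeps it away from the acetyl methyl group.

Step 3
Reactants: 3 3-acetyl-4,6-dihydroxy-2-methoxy-5-methylbenzaldehyde
Product: 4 3-acetyl-4,6-bis(benzyloxy)-2-methoxy-5-methylbenzaldehyde (ArCHO)
Conditions: BnBr (2.5 equiv), K2CO3, DMF, 60 °C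
Reagents that add atoms: benzyl bromide, BrCc1ccccc1
Why: Williamson etherification of both chelated phenols in a dipolar aprotic solvent, where O-alkylation is favoured and the fully substituted ring offers no aromatic C-alkylation site.

Step 4
Reactants: 4 3-acetyl-4,6-bis(benzyloxy)-2-methoxy-5-methylbenzaldehyde; 5 Meldrum's acid
Product: 9 3-Ar-propanoic acid, via arylidene Meldrum's acid 6 (not isolated), via alkylated Meldrum's acid 7 (not isolated), via malonic acid 8 (not isolated)
Conditions: HCO2H–Et3N (5:2), 95 °C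
Reagents that add atoms: none
Why: One-pot reductive alkylation of Meldrum's acid: Knoevenagel condensation to 6, conjugate hydride transfer from formate to 7, then acylal hydrolysis and decarboxylation through 8, none of which touches benzyl ethers or the hindered ketone.

Step 5
Reactants: 10 trichloroethylene
Product: 15 tert-butoxyacetylene, via dichloroacetylene 11 (not isolated), via (E)-1,2-dichloro-1-tert-butoxyethene 12 (not isolated), via tert-butyl chloroethynyl ether 13 (not isolated), via lithium tert-butoxyacetylide 14 (not isolated)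
Conditions: t-BuOK, THF, −50 °C → rt; n-BuLi (2.2 equiv), −78 → −40 °C; H2O, −78 °C; kept as a cold, dried, titrated solution
Reagents that add atoms: potassium tert-butoxide, CC(C)(C)[O-].[K+]
Why: Dehydrochlorination to 11 and anti addition of tert-butoxide give 12, which n-BuLi converts by elimination to 13 and chlorine–lithium exchange to acetylide 14, protonated cold because the alkyne loses isobutene by retro-ene reaction on warming.

Step 6
Reactants: 9 3-Ar-propanoic acid; 15 tert-butoxyacetylene
Product: 18 4-[[3-acetyl-4,6-bis(benzyloxy)-2-methoxy-5-methylphenyl]methyl]-3-tert-butoxycyclobut-2-en-1-one (racemic), via acid chloride 16 (not isolated), via aldoketene 17 (not isolated)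
Conditions: (COCl)2, cat. DMF, CH2Cl2, 0 °C → rt, evaporate; then slow addition to 15 (4 equiv), Et3N, Et2O–hexane, 0 °C → rt
Reagents that add atoms: none
Why: Dehydrochlorination of 16 by Et3N gives aldoketene 17, which the excess alkyne traps in a thermal ketene–ynol ether (2+2) cycloaddition, its nucleophilic CH terminus bonding to the ketene carbonyl carbon so that OtBu sits at C3 and the CH2Ar group at C4; the new C4 stereocentre forms racemic and is erased in step 8.

Step 7
Reactants: 19 chloroacetaldehyde dimethyl acetal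
Product: 22 methoxyacetylene, via 1-chloro-2-methoxyethene 20 (not isolated), via sodium methoxyacetylide 21 (not isolated)
Conditions: NaNH2 (3.3 equiv), NH3(l), −33 °C; evaporate NH3; sat. aq NaCl, −70 °C; distil into a cold trap
Reagents that add atoms: none
Why: Two successive amide-induced eliminations (methanol, then HCl) give the alkoxyacetylene, which is held as its sodium acetylide 21 until the cold aqueous quench, the classical preparation of alkoxyacetylenes from chloroacetals.

Step 8
Reactants: 18 4-(ArCH2)-3-tert-butoxycyclobut-2-en-1-one; 22 methoxyacetylene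
Product: 27 1-[2,4-bis(benzyloxy)-5-[(2-tert-butoxy-6-hydroxy-4-methoxyphenyl)methyl]-6-methoxy-3-methylphenyl]ethanone, via vinylketene 23 (not isolated), via vinylcyclobutenone 24 (not isolated), via dienylketene 25 (not isolated), via cyclohexadienone 26 (not isolated)
Conditions: 22 (5 equiv), toluene, sealed tube, 80 °C → 120 °C
Reagents that add atoms: none
Why: Danheiser benzannulation: thermal 4π opening of 18 (its ring bond C1–C4, the future C3–C4 of ring A, is cleaved with CH2Ar turning outward) gives vinylketene 23, whose ketene C=C adds methoxyacetylene in a (2+2) cycloaddition to 24, which opens again to dienylketene 25. Ring A then closes by a thermally allowed disrotatory 6π electrocyclisation of 25 that re-forms C3–C4 and gives dienone 26, and enolisation delivers the phenol. The closest precedent is the known thermal benzannulation of cyclobutenones with alkoxyacetylenes to resorcinol monoethers. No stereocentre survives, since the racemic centres of 18, 24 and 26 all become sp2 carbons of the arene. The one selectivity needed is the orientation of the ketene–alkyne addition, and the polarisation of the ynol ether secures it: its nucleophilic CH terminus bonds to the ketene carbonyl carbon, so OMe ends on C1 para to the bridge and the ketene oxygen becomes the C3 hydroxyl. Ring B is fully substituted and only a spectator, and methoxyacetylene, lacking a β-hydrogen, cannot fragment by retro-ene reaction at the temperature the donor-stabilised cyclobutenone needs to open.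

Step 9
Reactants: 27 1-[2,4-bis(benzyloxy)-5-[(2-tert-butoxy-6-hydroxy-4-methoxyphenyl)methyl]-6-methoxy-3-methylphenyl]ethanone
Product: 28 1-[2,4-bis(benzyloxy)-5-[(2,6-dihydroxy-4-methoxyphenyl)methyl]-6-methoxy-3-methylphenyl]ethanone
Conditions: TFA–CH2Cl2 (1:9), 1,3-dimethoxybenzene (5 equiv), 0 °C
Reagents that add atoms: none
Why: Acidolysis (SN1) of the aryl tert-butyl ether, the tert-butyl cation being taken up by 1,3-dimethoxybenzene, while benzyl ethers, the ketone and the diarylmethane link should withstand dilute TFA at 0 °C.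

Step 10
Reactants: 28 1-[2,4-bis(benzyloxy)-5-[(2,6-dihydroxy-4-methoxyphenyl)methyl]-6-methoxy-3-methylphenyl]ethanone
Product: 29 1-[5-[(3-acetyl-2,6-dihydroxy-4-methoxyphenyl)methyl]-2,4-bis(benzyloxy)-6-methoxy-3-methylphenyl]ethanone
Conditions: Ac2O (1.1 equiv), BF3·OEt2, EtOAc, 0 °C → rt; aq NaOAc work-up
Reagents that add atoms: acetic anhydride, CC(=O)OC(C)=O
Why: Friedel–Crafts C-acetylation (direct, or by O-acylation and Fries shift) of a phloroglucinol monomethyl ether: C2 and C6 of ring A are equivalent, ring B has no free carbon, and the chelated acetyl deactivates ring A against a second acylation.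

Step 11
Reactants: 29 1-[5-[(3-acetyl-2,6-dihydroxy-4-methoxyphenyl)methyl]-2,4-bis(benzyloxy)-6-methoxy-3-methylphenyl]ethanone
Product: 30 1-[5-[(3-acetyl-2,6-dihydroxy-4-methoxyphenyl)methyl]-2,4-dihydroxy-6-methoxy-3-methylphenyl]ethanone (target)
Conditions: H2 (1 atm), 10% Pd/C, EtOAc, rt
Reagents that add atoms: none
Why: Palladium-catalysed hydrogenolysis of the two benzyl aryl ethers under neutral conditions, which chelated aryl ketones and the diarylmethane survive at ambient pressure and temperature.

Compound list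
1 | 2',4'-dihydroxy-6'-methoxyacetophenone | CC(=O)c1c(O)cc(O)cc1OC | starting material
2 | 1-(2,4-dihydroxy-6-methoxy-3-methylphenyl)ethanone | CC(=O)c1c(O)c(C)c(O)cc1OC | intermediate
3 | 3-acetyl-4,6-dihydroxy-2-methoxy-5-methylbenzaldehyde | CC(=O)c1c(O)c(C)c(O)c(C=O)c1OC | intermediate
4 | 3-acetyl-4,6-bis(benzyloxy)-2-methoxy-5-methylbenzaldehyde | CC(=O)c1c(OCc2ccccc2)c(C)c(OCc2ccccc2)c(C=O)c1OC | intermediate
5 | Meldrum's acid (2,2-dimethyl-1,3-dioxane-4,6-dione) | CC1(C)OC(=O)CC(=O)O1 | starting material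
6 | 5-(Ar-methylidene)-2,2-dimethyl-1,3-dioxane-4,6-dione | CC(=O)c1c(OCc2ccccc2)c(C)c(OCc2ccccc2)c(C=C2C(=O)OC(C)(C)OC2=O)c1OC | intermediate
7 | 5-(ArCH2)-2,2-dimethyl-1,3-dioxane-4,6-dione | CC(=O)c1c(OCc2ccccc2)c(C)c(OCc2ccccc2)c(CC2C(=O)OC(C)(C)OC2=O)c1OC | intermediate
8 | 2-(ArCH2)propanedioic acid | CC(=O)c1c(OCc2ccccc2)c(C)c(OCc2ccccc2)c(CC(C(=O)O)C(=O)O)c1OC | intermediate
9 | 3-[3-acetyl-4,6-bis(benzyloxy)-2-methoxy-5-methylphenyl]propanoic acid | CC(=O)c1c(OCc2ccccc2)c(C)c(OCc2ccccc2)c(CCC(=O)O)c1OC | intermediate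
10 | trichloroethylene | ClC=C(Cl)Cl | starting material
11 | dichloroacetylene | ClC#CCl | intermediate
12 | (E)-1,2-dichloro-1-tert-butoxyethene | Cl/C=C(/Cl)OC(C)(C)C | intermediate
13 | tert-butyl chloroethynyl ether | ClC#COC(C)(C)C | intermediate
14 | lithium tert-butoxyacetylide | [Li+].[C-]#COC(C)(C)C | intermediate
15 | tert-butoxyacetylene | C#COC(C)(C)C | intermediate
16 | 3-Ar-propanoyl chloride | CC(=O)c1c(OCc2ccccc2)c(C)c(OCc2ccccc2)c(CCC(=O)Cl)c1OC | intermediate
17 | 3-Ar-prop-1-en-1-one (aldoketene ArCH2CH=C=O) | CC(=O)c1c(OCc2ccccc2)c(C)c(OCc2ccccc2)c(CC=C=O)c1OC | intermediate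
18 | 4-[[3-acetyl-4,6-bis(benzyloxy)-2-methoxy-5-methylphenyl]methyl]-3-tert-butoxycyclobut-2-en-1-one, racemic | CC(C)(C)OC1=CC(=O)C1Cc1c(OCc2ccccc2)c(C)c(OCc2ccccc2)c(C(C)=O)c1OC | intermediate
19 | chloroacetaldehyde dimethyl acetal (2-chloro-1,1-dimethoxyethane) | COC(CCl)OC | starting material
20 | 1-chloro-2-methoxyethene, E/Z mixture | COC=CCl | intermediate
21 | sodium methoxyacetylide | [Na+].[C-]#COC | intermediate
22 | methoxyacetylene | COC#C | intermediate
23 | (3Z)-5-Ar-3-tert-butoxypenta-1,3-dien-1-one (vinylketene) | O=C=C/C(OC(C)(C)C)=C/Cc1c(OCc2ccccc2)c(C)c(OCc2ccccc2)c(C(C)=O)c1OC | intermediate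
24 | 4-[(Z)-3-Ar-1-tert-butoxyprop-1-enyl]-3-methoxycyclobut-2-en-1-one, racemic | O=C1C=C(OC)C1/C(OC(C)(C)C)=C/Cc2c(OCc3ccccc3)c(C)c(OCc3ccccc3)c(C(C)=O)c2OC | intermediate
25 | (3E,5Z)-7-Ar-5-tert-butoxy-3-methoxyhepta-1,3,5-trien-1-one (dienylketene) | O=C=C/C(OC)=C\C(OC(C)(C)C)=C\Cc1c(OCc2ccccc2)c(C)c(OCc2ccccc2)c(C(C)=O)c1OC | intermediate
26 | 6-(ArCH2)-5-tert-butoxy-3-methoxycyclohexa-2,4-dien-1-one, racemic | O=C1C=C(OC)C=C(OC(C)(C)C)C1Cc2c(OCc3ccccc3)c(C)c(OCc3ccccc3)c(C(C)=O)c2OC | intermediate
27 | 1-[2,4-bis(benzyloxy)-5-[(2-tert-butoxy-6-hydroxy-4-methoxyphenyl)methyl]-6-methoxy-3-methylphenyl]ethanone | COc1cc(O)c(Cc2c(OCc3ccccc3)c(C)c(OCc3ccccc3)c(C(C)=O)c2OC)c(OC(C)(C)C)c1 | intermediate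
28 | 1-[2,4-bis(benzyloxy)-5-[(2,6-dihydroxy-4-methoxyphenyl)methyl]-6-methoxy-3-methylphenyl]ethanone | COc1cc(O)c(Cc2c(OCc3ccccc3)c(C)c(OCc3ccccc3)c(C(C)=O)c2OC)c(O)c1 | intermediate
29 | 1-[5-[(3-acetyl-2,6-dihydroxy-4-methoxyphenyl)methyl]-2,4-bis(benzyloxy)-6-methoxy-3-methylphenyl]ethanone | COc1cc(O)c(Cc2c(OCc3ccccc3)c(C)c(OCc3ccccc3)c(C(C)=O)c2OC)c(O)c1C(C)=O | intermediate
30 | 1-[5-[(3-acetyl-2,6-dihydroxy-4-methoxyphenyl)methyl]-2,4-dihydroxy-6-methoxy-3-methylphenyl]ethanone | COc1cc(O)c(Cc2c(O)c(C)c(O)c(C(C)=O)c2OC)c(O)c1C(C)=O | target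

Total steps: 11. Longest linear sequence: 9 (steps 1, 2, 3, 4, 6, 8, 9, 10, 11); steps 5 and 7 are one-step branches that supply the two alkoxyacetylenes.

Steps most likely to fail

1. Step 8. The donor-stabilised (vinylogous ester) cyclobutenone may open more slowly than its tert-butyl enol ether loses isobutene or the alkyne oligomerises, and the vinylketene may acylate the phenol as it forms. Fallback: ring A would then be bought instead of built. Setting out from aldehyde 4, NaBH4 (MeOH–THF, −10 °C) should reduce the formyl group selectively over the hindered ketone to the benzylic alcohol 1-[2,4-bis(benzyloxy)-5-(hydroxymethyl)-6-methoxy-3-methylphenyl]ethanone F1. F1 and an excess of acetophenone 1 with cat. Sc(OTf)3 in MeCN should then undergo Friedel–Crafts benzylation at C3' of 1, the carbon between its two hydroxyls. This gives 29 directly, so the route is rejoined at 29 and only step 11 remains.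

2. Step 6. Amine-promoted dimerisation of the unstabilised aldoketene and retro-ene decay of the tert-butyl ynol ether may outrun the cycloaddition. Fallback: the ketene would be made as its more electrophilic and less dimerisation-prone α-chloro analogue. Setting out from 4 and 5, the reductive alkylation would be stopped at 7 (Hantzsch ester, cat. L-proline, EtOH, rt), which is now isolated. NCS with K2CO3 in MeCN should chlorinate its acidic C5–H to 5-chloro-5-(ArCH2)-2,2-dimethyl-1,3-dioxane-4,6-dione F2. Hot aqueous AcOH should hydrolyse the acylal to 2-chloro-2-(ArCH2)propanedioic acid F3 and decarboxylate it to racemic 2-chloro-3-Ar-propanoic acid F4. Oxalyl chloride would give racemic 2-chloro-3-Ar-propanoyl chloride F5, and Et3N in the presence of 15 at −20 °C the chloroketene 2-chloro-3-Ar-prop-1-en-1-one F6. Its (2+2) cycloaddition should give racemic 4-chloro-4-(ArCH2)-3-tert-butoxycyclobut-2-en-1-one F7. Zn dust with AcOH and TMEDA in EtOH would remove the chlorine and return the route at 18.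

3. Step 10. Ipso protonation of ring A at C4 with loss of the ring-B benzyl group (retro-Friedel–Crafts cleavage of the diarylmethane), or acetolysis of the benzyl ethers, may compete with C-acylation. Fallback: the acetyl group would be brought in without any Lewis acid. From diol 28, NIS (1.0 equiv, MeCN, −20 °C) should iodinate one of the two equivalent free carbons of ring A to give 1-[2,4-bis(benzyloxy)-5-[(2,6-dihydroxy-3-iodo-4-methoxyphenyl)methyl]-6-methoxy-3-methylphenyl]ethanone F8. Stille coupling with tributyl(1-ethoxyvinyl)stannane (Pd(PPh3)4, a zerovalent palladium catalyst, toluene, 100 °C) should give the enol ether 1-[2,4-bis(benzyloxy)-5-[[3-(1-ethoxyvinyl)-2,6-dihydroxy-4-methoxyphenyl]methyl]-6-methoxy-3-methylphenyl]ethanone F9. Dilute aqueous HCl in THF would unmask the methyl ketone and rejoin the route at 29.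

Further compounds
F1 | step 8 | 1-[2,4-bis(benzyloxy)-5-(hydroxymethyl)-6-methoxy-3-methylphenyl]ethanone | CC(=O)c1c(OCc2ccccc2)c(C)c(OCc2ccccc2)c(CO)c1OC
F2 | step 6 | 5-chloro-5-(ArCH2)-2,2-dimethyl-1,3-dioxane-4,6-dione | CC(=O)c1c(OCc2ccccc2)c(C)c(OCc2ccccc2)c(CC2(Cl)C(=O)OC(C)(C)OC2=O)c1OC
F3 | step 6 | 2-chloro-2-(ArCH2)propanedioic acid | CC(=O)c1c(OCc2ccccc2)c(C)c(OCc2ccccc2)c(CC(Cl)(C(=O)O)C(=O)O)c1OC
F4 | step 6 | 2-chloro-3-Ar-propanoic acid, racemic | CC(=O)c1c(OCc2ccccc2)c(C)c(OCc2ccccc2)c(CC(Cl)C(=O)O)c1OC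
F5 | step 6 | 2-chloro-3-Ar-propanoyl chloride, racemic | CC(=O)c1c(OCc2ccccc2)c(C)c(OCc2ccccc2)c(CC(Cl)C(=O)Cl)c1OC
F6 | step 6 | 2-chloro-3-Ar-prop-1-en-1-one (chloroketene) | CC(=O)c1c(OCc2ccccc2)c(C)c(OCc2ccccc2)c(CC(Cl)=C=O)c1OC
F7 | step 6 | 4-chloro-4-(ArCH2)-3-tert-butoxycyclobut-2-en-1-one, racemic | CC(C)(C)OC1=CC(=O)C1(Cl)Cc1c(OCc2ccccc2)c(C)c(OCc2ccccc2)c(C(C)=O)c1OC
F8 | step 10 | 1-[2,4-bis(benzyloxy)-5-[(2,6-dihydroxy-3-iodo-4-methoxyphenyl)methyl]-6-methoxy-3-methylphenyl]ethanone | COc1cc(O)c(Cc2c(OCc3ccccc3)c(C)c(OCc3ccccc3)c(C(C)=O)c2OC)c(O)c1I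
F9 | step 10 | 1-[2,4-bis(benzyloxy)-5-[[3-(1-ethoxyvinyl)-2,6-dihydroxy-4-methoxyphenyl]methyl]-6-methoxy-3-methylphenyl]ethanone | CCOC(=C)c1c(OC)cc(O)c(Cc2c(OCc3ccccc3)c(C)c(OCc3ccccc3)c(C(C)=O)c2OC)c1O
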